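The electrophile went slowly after a quick start: the red run still held 91 % at 2.00 min and 78 % at 10.0 min.

| setting | red | amber | flask |
|---|---|---|---|
| electrophile | 0.14 M | 0.14 M | 0.14 M |
| protonated nucleophile | 0.13 M | 0.50 M | 0.252 M |
| gas | 27 mM (held) | 27 mM (held) | 27 mM (held) |
| remark | run made earlier | run made earlier |  |
| time |  |  | 8.0 min |

| run | time / min | electrophile / % | target / % |
|---|---|---|---|
| red | 2.00 | 91 | 11 |
| red | 4.00 | 84 | 16 |
| red | 6.00 | 83 | 20 |
| red | 8.00 | 78 | 19 |
| red | 10.0 | 78 | 27 |
| amber | 0.833 | 89 | 10 |
| amber | 2.50 | 85 | 16 |
| amber | 4.00 | 78 | 24 |
| amber | 6.00 | 75 | 26 |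
| amber | 10.0 | 66 | 36 |

(each reading ± 2 percentage points)

- at the start none of the gas is in solution
- the earlier runs do not show how much of nucleophile is bound; that part of a forecast is a guess

1. part of the electrophile that has reacted at 8.0 min
2. share of the unused nucleophile that is free and not bound as protonated nucleophile, at 8.0 min

I reckoned the new flask in two ways, first from the electrophile peak and then with a quotient built on the target peak. From the electrophile peak at 8.0 min, the red run had lost 22.0 % and the amber run, by the midpoint of its neighbouring readings, 29.5 %. Interpolating on the logarithm of the protonated nucleophile charge gave 25.7 % for the flask.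

For the target peak I needed a rule. At 10.0 min the loss rose as the 0.323 power of that charge, about a third, so I cubed. At 8.0 min the target read 26.6 mM in the red run and, by the same midpoint, 43.4 mM in the amber run. Dividing each cube by the electrophile left times the protonated nucleophile left, taken as charge minus target, gave 1.61 mM and 1.85 mM. Their mean, 1.73 mM, is my stall quotient. Applied to the flask, starting from the full charges and putting each result back as the amount reacted, it ran 28.1 %, 23.8 %, 24.5 % and ended at 24.4 %. That lies 1.3 percentage points below the first number, but the cubing came from the electrophile peak and both numbers rest on the same two runs, so their closeness was no check.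

The forecast, which differs slightly from both, said 25 % reacted and 25 % free, adding: “This is a guess, because the runs give only the ratio”.

    nucleophile + acid set free ⇌ protonated nucleophile, settled at all times (K = 468 M⁻¹)
    acid set free + free base ⇌ salt of the base (K = 2.24 × 10⁶ M⁻¹, k = 0.265 M⁻¹ s⁻¹)
    gas ⇌ free base, rate k3*(csat - [free base]) (kL = 0.262 s⁻¹)
    electrophile + nucleophile ⇌ acid set free + target (K = 0.270, k = 0.456 M⁻¹ s⁻¹)
    target → over-reaction product (k = 7.80 × 10⁻⁶ s⁻¹)

The flask gave 26.2 % reacted, and its free share was 11.0 %, 14 points below the forecast. At 8.00 min the forward rate of the electrophile step alone meant a half-life of 1.1 min, short against 8.0 min, yet 74 % of the electrophile remained. The flask's stall quotient came to 2.21 mM, above my 1.73 mM. The neighbour flask with 0.035 M electrophile reached 44.9 % reacted, a quotient of 0.851 mM.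

The data were generated by integration with constants of no real substance; noise was put on by code.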